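**Retrosynthetic overview**
- Target 17 is 5,7-dihydroxy-3-(4-hydroxyphenyl)-6-[(E)-4-hydroxy-3-methylbut-2-enyl]chromen-4-one; the last operations are global O-deprotection and C2=C3 dehydration of a 3-hydroxyisoflavanone.
- Feature used: in ring C, C4 (the carbonyl carbon) and C3 (the carbon carrying ring B) are both carbonyl carbons of an ether-tethered keto-aldehyde, so the C3–C4 bond is made with C4 as an acyl anion under carbene catalysis.
- The keto-aldehyde comes from O-phenacylation of a salicylaldehyde, made by ortho-formylation of a 4-substituted 3,5-bis(MOM)phenol; that phenol is symmetric about the side-chain axis, which fixes the side chain at C6.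
- The side chain comes from directed metalation between the two MOM ethers, prenylation, and (E)-selective SeO2 oxidation of the trans methyl group.
- Ring order: rings A and B are bought (phloroglucinol, 4-hydroxyphenacyl bromide); ring C is the only ring formed (step 10).

Key step: step 10

Remark (assumption): the target is achiral and its only stereo-element is the (E)-alkene, set in step 4. The C3 carbinol of the key-step product is formed racemic and is removed in step 11. Step 1 is a statistical bis-etherification whose product is separated by chromatography.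

**Step 1**
Reactants: 1 phloroglucinol
Product: 2 3,5-bis(methoxymethoxy)phenol
Conditions: MOMCl (2.0 equiv), i-Pr2NEt (2.5 equiv), CH2Cl2–DMF, 0 °C to rt; chromatography
Reagents that add atoms: chloromethyl methyl ether (MOMCl), COCCl
Why: Williamson-type O-alkylation of two of the three equivalent phenols should give the bis-MOM ether as the main component of a statistical mixture, from which the mono- and tris-ethers are separated and recycled.

**Step 2**
Reactants: 2 3,5-bis(methoxymethoxy)phenol
Product: 3 tert-butyl[3,5-bis(methoxymethoxy)phenoxy]dimethylsilane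
Conditions: TBSCl, imidazole, DMF, rt
Reagents that add atoms: tert-butyldimethylsilyl chloride, CC(C)(C)[Si](C)(C)Cl
Why: Standard silylation of the remaining phenol installs a bulky, non-coordinating group that tolerates butyllithium at 0 °C and can later be removed by mild base.

**Step 3**
Reactants: 3 tert-butyl[3,5-bis(methoxymethoxy)phenoxy]dimethylsilane; 4 prenyl bromide (1-bromo-3-methylbut-2-ene)
Product: 6 tert-butyl[3,5-bis(methoxymethoxy)-4-(3-methylbut-2-enyl)phenoxy]dimethylsilane, via aryllithium 5 (not isolated)
Conditions: n-BuLi, THF, 0 °C, 1 h; then prenyl bromide, -78 °C to rt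
Reagents that add atoms: none
Why: Directed ortho-metalation should occur at the carbon between the two chelating MOM ethers, while the bulky silyl ether shields the other two ring positions, and the aryllithium is then alkylated at the primary carbon of prenyl bromide (SN2).

**Step 4**
Reactants: 6 tert-butyl[3,5-bis(methoxymethoxy)-4-(3-methylbut-2-enyl)phenoxy]dimethylsilane
Product: 8 (E)-4-[4-(tert-butyldimethylsilyloxy)-2,6-bis(methoxymethoxy)phenyl]-2-methylbut-2-en-1-ol, via enal 7 (not isolated)
Conditions: SeO2 (30 mol%), t-BuOOH (3 equiv), salicylic acid (10 mol%), CH2Cl2, rt; then NaBH4, MeOH, 0 °C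
Reagents that add atoms: selenium dioxide, O=[Se]=O (transfers the oxygen atom); tert-butyl hydroperoxide, CC(C)(C)OO (terminal oxidant that restores SeO2)
Why: Catalytic SeO2 allylic oxidation (ene reaction, then [2,3]-sigmatropic shift) attacks the methyl group trans to the chain at the more substituted alkene terminus, which sets the (E)-alkene, and the borohydride treatment returns the over-oxidised enal to the same alcohol.

**Step 5**
Reactants: 8 (E)-4-[4-(tert-butyldimethylsilyloxy)-2,6-bis(methoxymethoxy)phenyl]-2-methylbut-2-en-1-ol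
Product: 9 tert-butyl{4-[(E)-4-(tert-butyldimethylsilyloxy)-3-methylbut-2-enyl]-3,5-bis(methoxymethoxy)phenoxy}dimethylsilane
Conditions: TBSCl, imidazole, CH2Cl2, rt
Reagents that add atoms: tert-butyldimethylsilyl chloride, CC(C)(C)[Si](C)(C)Cl
Why: Routine silylation of the primary allylic alcohol protects it against the later formylation and dehydration reagents and leaves a group that dilute acid removes at the end.

**Step 6**
Reactants: 9 tert-butyl{4-[(E)-4-(tert-butyldimethylsilyloxy)-3-methylbut-2-enyl]-3,5-bis(methoxymethoxy)phenoxy}dimethylsilane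
Product: 10 4-[(E)-4-(tert-butyldimethylsilyloxy)-3-methylbut-2-enyl]-3,5-bis(methoxymethoxy)phenol
Conditions: K2CO3, MeOH, 0 °C to rt; aq. NH4Cl work-up
Reagents that add atoms: none
Why: Base-mediated methanolysis should cleave only the aryl silyl ether, because phenoxide is a far better leaving group from silicon than the primary alkoxide; any aryl silyl ether already lost in step 4 converges here.

**Step 7**
Reactants: 10 4-[(E)-4-(tert-butyldimethylsilyloxy)-3-methylbut-2-enyl]-3,5-bis(methoxymethoxy)phenol
Product: 11 2-hydroxy-4,6-bis(methoxymethoxy)-5-[(E)-4-(tert-butyldimethylsilyloxy)-3-methylbut-2-enyl]benzaldehyde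
Conditions: MgCl2 (anhydrous), Et3N, (CH2O)n, THF, reflux; aq. NH4Cl work-up
Reagents that add atoms: paraformaldehyde (as formaldehyde), C=O
Why: In the magnesium-mediated ortho-formylation (Casnati–Skattebøl) the magnesium phenoxide delivers formaldehyde to the ortho carbon and a second formaldehyde oxidises the benzylic alkoxide by hydride transfer; the para position is blocked and the two ortho positions are equivalent, so a single aldehyde should form under basic conditions that spare the MOM and silyl ethers.

**Step 8**
Reactants: 12 2-bromo-1-(4-hydroxyphenyl)ethanone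
Product: 13 2-bromo-1-[4-(methoxymethoxy)phenyl]ethanone
Conditions: MOMCl (1.5 equiv), CH2Cl2, 0 °C; i-Pr2NEt added dropwise
Reagents that add atoms: chloromethyl methyl ether (MOMCl), COCCl
Why: MOM ether formation should outrun self-alkylation because MOMCl is a far faster electrophile than the bromoketone and is present in excess before the hindered base generates any phenoxide.

**Step 9**
Reactants: 11 2-hydroxy-4,6-bis(methoxymethoxy)-5-[(E)-4-(tert-butyldimethylsilyloxy)-3-methylbut-2-enyl]benzaldehyde; 13 2-bromo-1-[4-(methoxymethoxy)phenyl]ethanone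
Product: 14 2-[2-[4-(methoxymethoxy)phenyl]-2-oxoethoxy]-4,6-bis(methoxymethoxy)-5-[(E)-4-(tert-butyldimethylsilyloxy)-3-methylbut-2-enyl]benzaldehyde
Conditions: K2CO3, acetone, 0 °C to rt
Reagents that add atoms: none
Why: Williamson ether synthesis of the acidic salicylaldehyde phenol with a phenacyl bromide is fast at room temperature, and the low temperature and weak base should keep the Rap–Stoermer aldol closure to a 2-aroylbenzofuran from starting.

**Step 10**
Reactants: 14 2-[2-[4-(methoxymethoxy)phenyl]-2-oxoethoxy]-4,6-bis(methoxymethoxy)-5-[(E)-4-(tert-butyldimethylsilyloxy)-3-methylbut-2-enyl]benzaldehyde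
Product: 15 racemic 3-hydroxy-5,7-bis(methoxymethoxy)-3-[4-(methoxymethoxy)phenyl]-6-[(E)-4-(tert-butyldimethylsilyloxy)-3-methylbut-2-enyl]chroman-4-one
Conditions: 2-(pentafluorophenyl)-6,7-dihydro-5H-pyrrolo[2,1-c][1,2,4]triazol-2-ium tetrafluoroborate (20 mol%), Et3N (30 mol%), THF (0.05 M), rt to 40 °C, Ar
Reagents that add atoms: none
Why: Et3N deprotonates the triazolium salt to the carbene, which adds to the aldehyde and after proton transfer gives the Breslow intermediate, whose former aldehyde carbon (future C4) is nucleophilic; it adds to the tethered aryl ketone carbon (future C3), and collapse of the adduct releases the carbene and the C4 ketone. The closest known reaction type is the carbene-catalysed intramolecular crossed aldehyde–ketone benzoin of 2-(2-oxo-2-arylethoxy)benzaldehydes to 3-hydroxy-3-arylchroman-4-ones. Ring C closes in the 6-exo-trig mode, since the ketone oxygen stays outside the new six-membered ring. The new C3 carbinol stereocentre is not controlled (achiral catalyst, racemic product) and need not be, because step 11 removes it. The step needs aldehyde-to-ketone coupling to win over intermolecular aldehyde dimerisation and over base-mediated aldol closure of the ketone α-CH2 onto the aldehyde: only the aldehyde can form a Breslow intermediate, the short ether tether makes the six-membered closure fast, and the weak amine base, which suffices for this acidic triazolium salt, keeps ketone enolisation slow. The compact, electron-poor N-pentafluorophenyl carbene is chosen because the aldehyde is electron-rich and flanked by two ortho oxygen substituents.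

**Step 11**
Reactants: 15 racemic 3-hydroxy-5,7-bis(methoxymethoxy)-3-[4-(methoxymethoxy)phenyl]-6-[(E)-4-(tert-butyldimethylsilyloxy)-3-methylbut-2-enyl]chroman-4-one
Product: 16 5,7-bis(methoxymethoxy)-3-[4-(methoxymethoxy)phenyl]-6-[(E)-4-(tert-butyldimethylsilyloxy)-3-methylbut-2-enyl]chromen-4-one
Conditions: Burgess reagent (methyl N-(triethylammoniosulfonyl)carbamate), THF, 60 °C
Reagents that add atoms: none
Why: In the Burgess dehydration the sulfamate ester of the tertiary alcohol should undergo syn elimination with the cis hydrogen at C2, the only β-hydrogens available, driven by formation of the aromatic 4-pyranone and erasing the racemic stereocentre under neutral conditions that spare all protecting groups.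

**Step 12**
Reactants: 16 5,7-bis(methoxymethoxy)-3-[4-(methoxymethoxy)phenyl]-6-[(E)-4-(tert-butyldimethylsilyloxy)-3-methylbut-2-enyl]chromen-4-one
Product: 17 5,7-dihydroxy-3-(4-hydroxyphenyl)-6-[(E)-4-hydroxy-3-methylbut-2-enyl]chromen-4-one
Conditions: HCl (ca. 1 M) in MeOH–THF, rt to 45 °C
Reagents that add atoms: none
Why: Acid-catalysed acetal exchange with methanol should remove the three aryl MOM ethers and acid methanolysis the silyl ether, while the dilute acid and moderate temperature are chosen to spare the allylic alcohol and the trisubstituted (E)-alkene from ionisation or cyclisation onto the flanking phenols.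

**Compound list**
1 | phloroglucinol | Oc1cc(O)cc(O)c1 | starting material
2 | 3,5-bis(methoxymethoxy)phenol | COCOc1cc(O)cc(OCOC)c1 | intermediate
3 | tert-butyl[3,5-bis(methoxymethoxy)phenoxy]dimethylsilane | COCOc1cc(O[Si](C)(C)C(C)(C)C)cc(OCOC)c1 | intermediate
4 | prenyl bromide (1-bromo-3-methylbut-2-ene) | CC(C)=CCBr | starting material
5 | [4-(tert-butyldimethylsilyloxy)-2,6-bis(methoxymethoxy)phenyl]lithium (aryllithium, not isolated) | [Li]c1c(OCOC)cc(O[Si](C)(C)C(C)(C)C)cc1OCOC | intermediate
6 | tert-butyl[3,5-bis(methoxymethoxy)-4-(3-methylbut-2-enyl)phenoxy]dimethylsilane | CC(C)=CCc1c(OCOC)cc(O[Si](C)(C)C(C)(C)C)cc1OCOC | intermediate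
7 | (E)-4-[4-(tert-butyldimethylsilyloxy)-2,6-bis(methoxymethoxy)phenyl]-2-methylbut-2-enal (enal, not isolated) | O=C/C(C)=C/Cc1c(OCOC)cc(O[Si](C)(C)C(C)(C)C)cc1OCOC | intermediate
8 | (E)-4-[4-(tert-butyldimethylsilyloxy)-2,6-bis(methoxymethoxy)phenyl]-2-methylbut-2-en-1-ol | OC/C(C)=C/Cc1c(OCOC)cc(O[Si](C)(C)C(C)(C)C)cc1OCOC | intermediate
9 | tert-butyl{4-[(E)-4-(tert-butyldimethylsilyloxy)-3-methylbut-2-enyl]-3,5-bis(methoxymethoxy)phenoxy}dimethylsilane | CC(C)(C)[Si](C)(C)OC/C(C)=C/Cc1c(OCOC)cc(O[Si](C)(C)C(C)(C)C)cc1OCOC | intermediate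
10 | 4-[(E)-4-(tert-butyldimethylsilyloxy)-3-methylbut-2-enyl]-3,5-bis(methoxymethoxy)phenol | CC(C)(C)[Si](C)(C)OC/C(C)=C/Cc1c(OCOC)cc(O)cc1OCOC | intermediate
11 | 2-hydroxy-4,6-bis(methoxymethoxy)-5-[(E)-4-(tert-butyldimethylsilyloxy)-3-methylbut-2-enyl]benzaldehyde | O=Cc1c(O)cc(OCOC)c(C/C=C(\C)CO[Si](C)(C)C(C)(C)C)c1OCOC | intermediate
12 | 2-bromo-1-(4-hydroxyphenyl)ethanone | O=C(CBr)c1ccc(O)cc1 | starting material
13 | 2-bromo-1-[4-(methoxymethoxy)phenyl]ethanone | COCOc1ccc(C(=O)CBr)cc1 | intermediate
14 | 2-[2-[4-(methoxymethoxy)phenyl]-2-oxoethoxy]-4,6-bis(methoxymethoxy)-5-[(E)-4-(tert-butyldimethylsilyloxy)-3-methylbut-2-enyl]benzaldehyde | O=Cc1c(OCC(=O)c2ccc(OCOC)cc2)cc(OCOC)c(C/C=C(\C)CO[Si](C)(C)C(C)(C)C)c1OCOC | intermediate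
15 | racemic 3-hydroxy-5,7-bis(methoxymethoxy)-3-[4-(methoxymethoxy)phenyl]-6-[(E)-4-(tert-butyldimethylsilyloxy)-3-methylbut-2-enyl]chroman-4-one | OC1(c2ccc(OCOC)cc2)COc2cc(OCOC)c(C/C=C(\C)CO[Si](C)(C)C(C)(C)C)c(OCOC)c2C1=O | intermediate
16 | 5,7-bis(methoxymethoxy)-3-[4-(methoxymethoxy)phenyl]-6-[(E)-4-(tert-butyldimethylsilyloxy)-3-methylbut-2-enyl]chromen-4-one | COCOc1ccc(cc1)-c1coc2cc(OCOC)c(C/C=C(\C)CO[Si](C)(C)C(C)(C)C)c(OCOC)c2c1=O | intermediate
17 | 5,7-dihydroxy-3-(4-hydroxyphenyl)-6-[(E)-4-hydroxy-3-methylbut-2-enyl]chromen-4-one | C/C(=C\Cc1c(O)cc2occ(-c3ccc(O)cc3)c(=O)c2c1O)CO | target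

**Step count**
Total: 12 steps. Longest linear sequence: 11 steps (steps 1–7 and 9–12 from phloroglucinol); step 8 prepares the ring-B fragment.

**Steps most likely to fail**

Step 10. The electron-rich, doubly ortho-oxygenated aldehyde may form the Breslow intermediate too slowly, so that base-mediated aldol closure to a benzofuran consumes the keto-aldehyde. The fallback is the classical deoxybenzoin route; it sets out from 11, bypasses steps 9–11, and comes back at 16. [4-(Methoxymethoxy)benzyl]magnesium chloride F1, prepared from purchased 1-(chloromethyl)-4-(methoxymethoxy)benzene and Mg in THF, is added in excess (THF, 0 °C) to salicylaldehyde 11 to give the racemic carbinol 1-{2-hydroxy-4,6-bis(methoxymethoxy)-5-[(E)-4-(tert-butyldimethylsilyloxy)-3-methylbut-2-enyl]phenyl}-2-[4-(methoxymethoxy)phenyl]ethanol F2. MnO2 (CH2Cl2, rt) should oxidise the benzylic alcohol to the 2-hydroxydeoxybenzoin 1-{2-hydroxy-4,6-bis(methoxymethoxy)-5-[(E)-4-(tert-butyldimethylsilyloxy)-3-methylbut-2-enyl]phenyl}-2-[4-(methoxymethoxy)phenyl]ethanone F3. Heating F3 with N,N-dimethylformamide dimethyl acetal (toluene, 90 °C) installs C2 as an enaminone, and the free ortho phenol closes ring C with loss of dimethylamine to give 16.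

Step 4. Conversion may be low, and oxidation may run on to the enal or attack the doubly activated benzylic–allylic CH2. The fallback is an olefination sequence; it sets out from 6 and comes back at 8. Lemieux–Johnson cleavage of the prenyl alkene (OsO4 2 mol%, NaIO4, 2,6-lutidine, dioxane–H2O, rt) gives 2-[4-(tert-butyldimethylsilyloxy)-2,6-bis(methoxymethoxy)phenyl]acetaldehyde F4. Wittig reaction with the stabilised ylide ethyl 2-(triphenylphosphoranylidene)propanoate (CH2Cl2, rt) should give ethyl (E)-4-[4-(tert-butyldimethylsilyloxy)-2,6-bis(methoxymethoxy)phenyl]-2-methylbut-2-enoate F5 with the usual high (E) preference. DIBAL-H (CH2Cl2, -78 °C) then reduces the ester to allylic alcohol 8.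

Step 9. Under carbonate the new ketone α-CH2 may condense with the ortho aldehyde (Rap–Stoermer closure and dehydration) during or after the alkylation. The fallback is a base-free etherification; it sets out from 13 and 11 and comes back at 14. Bromoketone 13 is converted (HCO2Na, EtOH–H2O, reflux) to 2-hydroxy-1-[4-(methoxymethoxy)phenyl]ethanone F6. F6 is coupled with phenol 11 under Mitsunobu conditions (PPh3, DIAD, THF, 0 °C to rt), which form the same aryl ether without an enolate-forming medium.

**Further compounds**
F1 | step 10 | [4-(methoxymethoxy)benzyl]magnesium chloride | COCOc1ccc(C[Mg]Cl)cc1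
F2 | step 10 | racemic 1-{2-hydroxy-4,6-bis(methoxymethoxy)-5-[(E)-4-(tert-butyldimethylsilyloxy)-3-methylbut-2-enyl]phenyl}-2-[4-(methoxymethoxy)phenyl]ethanol | OC(Cc1ccc(OCOC)cc1)c1c(O)cc(OCOC)c(C/C=C(\C)CO[Si](C)(C)C(C)(C)C)c1OCOC
F3 | step 10 | 1-{2-hydroxy-4,6-bis(methoxymethoxy)-5-[(E)-4-(tert-butyldimethylsilyloxy)-3-methylbut-2-enyl]phenyl}-2-[4-(methoxymethoxy)phenyl]ethanone | O=C(Cc1ccc(OCOC)cc1)c1c(O)cc(OCOC)c(C/C=C(\C)CO[Si](C)(C)C(C)(C)C)c1OCOC
F4 | step 4 | 2-[4-(tert-butyldimethylsilyloxy)-2,6-bis(methoxymethoxy)phenyl]acetaldehyde | O=CCc1c(OCOC)cc(O[Si](C)(C)C(C)(C)C)cc1OCOC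
F5 | step 4 | ethyl (E)-4-[4-(tert-butyldimethylsilyloxy)-2,6-bis(methoxymethoxy)phenyl]-2-methylbut-2-enoate | CCOC(=O)/C(C)=C/Cc1c(OCOC)cc(O[Si](C)(C)C(C)(C)C)cc1OCOC
F6 | step 9 | 2-hydroxy-1-[4-(methoxymethoxy)phenyl]ethanone | COCOc1ccc(C(=O)CO)cc1
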